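(The numbers in the tables are simulated for substances that don't exist, noise included.)

The midnight run shows the pattern: its substrate read 68.9% at 1.50 min and 68.4% at 3.00 min, so it stalled with most of its substrate unused. Here is what you have and what is asked.

| setting | dusk | summer | midnight | flask |
|---|---|---|---|---|
| substrate | 0.40 M | 0.40 M | 0.80 M | 0.40 M |
| coupling partner | 0.45 M | 0.70 M | 0.32 M | 0.320 M |
| remark | run made earlier | run made earlier | run made earlier |  |
| time |  |  |  | 5.0 min |

| run | time / min | single product / % | substrate / % |
|---|---|---|---|
| dusk | 0.167 | 13.0 | 76.5 |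
| dusk | 0.500 | 17.1 | 54.0 |
| dusk | 0.833 | 16.8 | 44.5 |
| dusk | 1.33 | 15.4 | 37.5 |
| dusk | 2.00 | 14.5 | 33.0 |
| dusk | 2.50 | 14.3 | 31.8 |
| dusk | 3.00 | 14.1 | 31.2 |
| summer | 0.250 | 17.1 | 56.1 |
| summer | 0.333 | 16.7 | 48.1 |
| summer | 0.500 | 15.9 | 38.2 |
| summer | 0.833 | 12.4 | 27.0 |
| summer | 1.33 | 10.2 | 19.3 |
| summer | 2.00 | 7.0 | 14.1 |
| summer | 3.00 | 6.0 | 10.5 |
| midnight | 0.250 | 11.0 | 80.6 |
| midnight | 0.417 | 12.9 | 74.9 |
| midnight | 0.833 | 14.6 | 70.5 |
| midnight | 1.50 | 15.3 | 68.9 |
| midnight | 3.00 | 14.9 | 68.4 |

(scatter of a reading: 0.3 percentage points)

- what was read earlier has a scatter of 0.3 percentage points, one standard deviation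

* how much single product there is at 5.0 min, in percent of the substrate charged
* concentration of by-product in solution at 5.0 min, in percent of saturation

Watch [coupling partner], since the stalls point to it as the limiting reagent. On the fastest rung, single product climbs: the dusk run reads 17.1% at 0.500 min. Next comes the stall. The midnight run had levelled off by about 1.50 min with the same partner charge as this flask. As a rough guess, not a rate law, I stretch that time by the ratio of the substrate charges, which gives 3.00 min for this flask, shorter than the asked 5.0 min. So on the slowest rung this flask should stand still, and the question becomes how much substrate the charge pays for.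

Take the partner price: partner charged per substrate lost at a stall. It reads 1.64 at dusk, with 1.12 equivalents, and 1.27 at midnight, with 0.400. Interpolating to 0.800 equivalents, with slope 0.509, I get 1.47, which leaves 45.6% substrate. Dusk read 16.8% single product at a similar 44.5% substrate, so I commit to about that.

The forecast says 15.5% and 85%, adding “the saturation figure is largely a guess”.

The simulation gives 16.8% and 99.9%.

    substrate + coupling partner → single product + by-product (k = 0.0490 M⁻¹ s⁻¹)
    substrate + coupling partner → other mono adduct + by-product (k = 0.0180 M⁻¹ s⁻¹)
    coupling partner + single product → double product + by-product (k = 0.150 M⁻¹ s⁻¹)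
    coupling partner + other mono adduct → double product + by-product (k = 0.0340 M⁻¹ s⁻¹)
    crystals ⇌ by-product, rate k5*(cs5 - [by-product]) while solid is left; crystals form when [by-product] > cs5 (solubility = 0.320 M, k = 0.250 s⁻¹)

This flask has come to rest. Its coupling partner is down to 0.056% of the charge at 5.0 min. Ten times the time changes nothing in single product, which stands at 16.8% at 50.0 min. Substrate stays at 45.8%, by-product at 0.320 M, and crystals at 0 M. The price actually paid is 1.48.

For the neighbour charged with 0.080 M of partner, the same line, extended to 0.200 equiv, gives a price of 1.16 and 82.8% substrate left. The computed neighbour holds 83%.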